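**Retrosynthetic overview**

- The only purchased stereocentre is C7, from O-benzyl-L-tyrosine (1), carried through hydroxy acid (2) and benzyl ester/ether (3) to the α-benzyloxy aldehyde (4).
- The achiral aryl/C2–C5 unit is dehydrozingerone (5), converted to the 2-silyloxy-1,3-diene (6).
- Key disconnection: the tetrahydropyran (the only ring made) is cut at O1–C2 and C5–C6, i.e. a chelation-controlled hetero-Diels–Alder of 4 with 6 giving 2,6-cis pyranone (7). C7 controls C6, and C6 controls C2.
- C4–OH comes from axial-selective reduction of 7 to 8 (the ring controls C4); final O-debenzylation gives rhoiptelol B (9).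

Assumptions: ring numbering is O1, C2 (aryl), C4 (OH), C6, with side chain C7 (carbinol) and C8 (CH2Ar). The target is (2R,4S,6S)-2-aryl-6-[(1S)-…]: 2,6-cis, 4-OH trans to both, C6–O/C7–O syn. BnBr and TMSOTf are treated as reagents and not numbered. A one-pot work-up counts within its step.

**Step 1**
Reactants: 1, O-benzyl-L-tyrosine
Product: 2, (S)-3-[4-(benzyloxy)phenyl]-2-hydroxypropanoic acid
Conditions: NaNO2, 1 M H2SO4, dioxane/H2O, 0 °C → rt; recrystallise
Reagents that add atoms: water, O
Why: Diazotisation of the α-amino acid proceeds through an α-lactone (carboxylate participation, double inversion), so water delivers the OH with net retention and the (S) centre (future C7) is kept.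

**Step 2**
Reactants: 2, (S)-3-[4-(benzyloxy)phenyl]-2-hydroxypropanoic acid
Product: 3, benzyl (S)-2-(benzyloxy)-3-[4-(benzyloxy)phenyl]propanoate
Conditions: BnBr (3 equiv), Ag2O (3 equiv), CH2Cl2/Et2O, 4 Å MS, rt, dark
Reagents that add atoms: benzyl bromide, BrCc1ccccc1
Why: Silver-oxide-promoted Williamson etherification/carboxylate alkylation is essentially neutral, so both the acid and the activated α-hydroxyl are benzylated without base-induced epimerisation; the C7–OBn is the chelating group needed in step 5.

**Step 3**
Reactants: 3, benzyl (S)-2-(benzyloxy)-3-[4-(benzyloxy)phenyl]propanoate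
Product: 4, (S)-2-(benzyloxy)-3-[4-(benzyloxy)phenyl]propanal
Conditions: DIBAL-H (1.1 equiv), CH2Cl2, −78 °C; MeOH then Rochelle salt; use crude immediately
Reagents that add atoms: none
Why: DIBAL partial reduction of an α-alkoxy ester stops at the chelated aluminium hemiacetal at −78 °C and releases the aldehyde only on work-up; immediate use avoids α-epimerisation.

**Step 4**
Reactants: 5, dehydrozingerone [(E)-4-(4-hydroxy-3-methoxyphenyl)but-3-en-2-one]
Product: 6, (E)-1-[3-methoxy-4-(trimethylsilyloxy)phenyl]-3-(trimethylsilyloxy)buta-1,3-diene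
Conditions: TMSOTf (2.3 equiv), Et3N (3.5 equiv), Et2O, 0 °C → rt; pentane extraction, use crude
Reagents that add atoms: trimethylsilyl triflate, C[Si](C)(C)OS(=O)(=O)C(F)(F)F
Why: Silyl triflate/amine soft enolisation silylates the phenol and converts the methyl ketone (the only enolisable site) into the enol silane, giving the 2-silyloxydiene with the E-styryl geometry untouched.

**Step 5**
Reactants: 4, (S)-2-(benzyloxy)-3-[4-(benzyloxy)phenyl]propanal; 6, the bis-TMS diene (1.5 equiv)
Product: 7, (2R,6S)-6-{(1S)-1-(benzyloxy)-2-[4-(benzyloxy)phenyl]ethyl}-2-(4-hydroxy-3-methoxyphenyl)tetrahydro-4H-pyran-4-one (2,6-cis)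
Conditions: MgBr2·OEt2 (2.5 equiv, premixed with 4), CH2Cl2, −78 → 0 °C; then TFA, CH2Cl2, 0 °C → rt
Reagents that add atoms: none
Why: In this hetero-Diels–Alder (aldehyde–silyloxydiene [4+2]) the Mg chelate between C=O and C7–OBn exposes the face anti to the CH2Ar group, setting C6 as (S), syn to C7 (Cram-chelate), and the TFA work-up cleaves the enol silane and ArO–TMS while funnelling any trans adduct or uncyclised aldol material to the diequatorial 2,6-cis pyranone (C2 = R) through reversible ionisation of the electron-rich benzylic C2–O1 bond, which leaves C6 untouched.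

**Step 6**
Reactants: 7, the 2,6-cis pyranone
Product: 8, (2R,4S,6S)-6-{(1S)-1-(benzyloxy)-2-[4-(benzyloxy)phenyl]ethyl}-2-(4-hydroxy-3-methoxyphenyl)tetrahydro-2H-pyran-4-ol (4-OH axial)
Conditions: L-Selectride (3 equiv), THF, −78 °C; aq. NH4Cl, NaBO3 work-up
Reagents that add atoms: none
Why: The bulky hydride attacks the chair pyranone (both substituents equatorial) from the equatorial direction, giving the axial alcohol trans to the C2 and C6 groups, i.e. (4S); one equivalent is consumed by the phenol and benzyl ethers are inert.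

**Step 7**
Reactants: 8, the dibenzyl axial alcohol
Product: 9, rhoiptelol B, (2R,4S,6S)-2-(4-hydroxy-3-methoxyphenyl)-6-[(1S)-1-hydroxy-2-(4-hydroxyphenyl)ethyl]tetrahydro-2H-pyran-4-ol
Conditions: H2 (1 atm), 10% Pd/C, EtOAc/MeOH, rt; stop at 2 equiv H2
Reagents that add atoms: none
Why: Hydrogenolysis removes the phenolic and secondary benzyl ethers without touching a stereocentre, while the ring benzylic C2–O1 bond is much slower to cleave under neutral, acid-free conditions (as in C-aryl glycoside debenzylations).

**Compound list**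

1 | O-benzyl-L-tyrosine | N[C@@H](Cc1ccc(OCc2ccccc2)cc1)C(=O)O | starting material
2 | (S)-3-[4-(benzyloxy)phenyl]-2-hydroxypropanoic acid | O[C@@H](Cc1ccc(OCc2ccccc2)cc1)C(=O)O | intermediate
3 | benzyl (S)-2-(benzyloxy)-3-[4-(benzyloxy)phenyl]propanoate | O=C(OCc1ccccc1)[C@H](Cc1ccc(OCc2ccccc2)cc1)OCc1ccccc1 | intermediate
4 | (S)-2-(benzyloxy)-3-[4-(benzyloxy)phenyl]propanal | O=C[C@H](Cc1ccc(OCc2ccccc2)cc1)OCc1ccccc1 | intermediate
5 | dehydrozingerone, (E)-4-(4-hydroxy-3-methoxyphenyl)but-3-en-2-one | CC(=O)/C=C/c1ccc(O)c(OC)c1 | starting material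
6 | (E)-1-[3-methoxy-4-(trimethylsilyloxy)phenyl]-3-(trimethylsilyloxy)buta-1,3-diene | C=C(O[Si](C)(C)C)/C=C/c1ccc(O[Si](C)(C)C)c(OC)c1 | intermediate
7 | (2R,6S)-6-{(1S)-1-(benzyloxy)-2-[4-(benzyloxy)phenyl]ethyl}-2-(4-hydroxy-3-methoxyphenyl)tetrahydro-4H-pyran-4-one | COc1cc([C@H]2CC(=O)C[C@@H]([C@@H](OCc3ccccc3)Cc3ccc(OCc4ccccc4)cc3)O2)ccc1O | intermediate
8 | (2R,4S,6S)-6-{(1S)-1-(benzyloxy)-2-[4-(benzyloxy)phenyl]ethyl}-2-(4-hydroxy-3-methoxyphenyl)tetrahydro-2H-pyran-4-ol | COc1cc([C@H]2C[C@H](O)C[C@@H]([C@@H](OCc3ccccc3)Cc3ccc(OCc4ccccc4)cc3)O2)ccc1O | intermediate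
9 | rhoiptelol B | COc1cc([C@H]2C[C@H](O)C[C@@H]([C@@H](O)Cc3ccc(O)cc3)O2)ccc1O | target

**Totals**

Total steps: 7. Longest linear sequence: 6 (steps 1, 2, 3, 5, 6, 7); step 4 is the one-step branch.

**Three steps most likely to fail**

1. Step 5 (cycloaddition). The unactivated 2-silyloxydiene may react sluggishly or partly by an open aldol path, chelate control may be incomplete, and the acid equilibration may leave ring-opened enone. Fallback: run the better-precedented MgBr2 cyclocondensation of 4 with Danishefsky's diene (1-methoxy-3-trimethylsilyloxybutadiene) to the 2,3-dihydropyran-4-one, add the aryl group by conjugate addition, and equilibrate C2 to the 2,6-cis isomer under acid.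
2. Step 7 (hydrogenolysis). The electron-rich benzylic ring C2–O1 bond may be cleaved along with the slow secondary benzyl ether. Fallback: carry acid-labile PMB ethers instead of benzyl (PMB still chelates Mg), so that they are removed in the TFA work-up of step 5 and no hydrogenolysis is needed.
3. Step 3 (aldehyde). Over-reduction to the alcohol or α-epimerisation of the aldehyde would erode yield and the C7 stereocentre. Fallback: reduce 3 fully to the primary alcohol (LiAlH4) and oxidise it (Parikh–Doering or Dess–Martin) immediately before step 5.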